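The oxolane ring is opened at O1–C2 and C3–C4, and the guaiacyl ring is detached from C7′. The plan exploits that ring carbon C3, which carries the acetoxymethyl arm, lies between benzylic C2 and C4 (the carbon bearing C7′) and can therefore start as a malonate carbon. A single palladium-catalysed operation joins an arylidene malonate (C2, C3 and the catechol ring), propargyl alcohol (O1, C5, C4, C7′) and a guaiacyl iodide, closes the oxolane and fixes C2 by dynamic kinetic resolution. Its precursor is the dibenzyl-protected 3,4-dihydroxybenzylidene malonate. C3 and C4 are afterwards set relative to C2 by equilibration and hydrogenation.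

Key step: step 3

Remark (numbering): oxolane atoms are O1, C2 (catechol ring), C3 (acetoxymethyl), C4 (benzyl) and C5; C7′ is the benzylic carbon on C4. The target is (2S,3R,4R), that is 2,3-trans and 3,4-cis.

Remark (descriptors): C2 is formally R in diester 8 and S from 9 onwards only because the priority of C3 changes; the spatial arrangement is the same throughout and is that of the target.

Remark (stoichiometry): the coupling releases iodide as LiI, so the alkoxide base is used in slight excess over 3 and not in a catalytic amount.

Assumption: the sense of induction of the chiral ligand cannot be predicted with confidence; the enantiomer of DTBM-SEGPHOS to be used is the one that delivers 8.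

Step 1
Reactants: 1 3,4-bis(benzyloxy)benzaldehyde; 2 dimethyl malonate
Product: 3 dimethyl 2-[3,4-bis(benzyloxy)benzylidene]malonate
Conditions: piperidine (cat.), AcOH (cat.), toluene, reflux, Dean–Stark
Reagents that add atoms: none
Why: Knoevenagel condensation, in which the malonate attacks the piperidine-derived iminium ion of the aldehyde and azeotropic removal of water drives the equilibrium to the arylidene malonate, which has no geometric isomers because both esters are the same.

Step 2
Reactants: 4 4-iodo-2-methoxyphenol
Product: 5 1-(benzyloxy)-4-iodo-2-methoxybenzene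
Conditions: BnBr, K2CO3, DMF, 25 °C
Reagents that add atoms: benzyl bromide, BrCc1ccccc1
Why: Williamson ether synthesis, in which the phenoxide formed with K2CO3 displaces bromide from benzyl bromide while the aryl iodide is inert.

Step 3
Reactants: 3 dimethyl 2-[3,4-bis(benzyloxy)benzylidene]malonate; 6 propargyl alcohol; 5 1-(benzyloxy)-4-iodo-2-methoxybenzene
Product: 8 dimethyl (2R,4Z)-4-[4-(benzyloxy)-3-methoxybenzylidene]-2-[3,4-bis(benzyloxy)phenyl]oxolane-3,3-dicarboxylate, via lithium oxa-Michael adduct 7 (not isolated)
Conditions: 6 (1.5 equiv), n-BuLi (1.2 equiv), THF, 0 °C; then 3, 5 (1.2 equiv), Pd2(dba)3 (2.5 mol %), DTBM-SEGPHOS (6 mol %; ligand enantiomer chosen for the 2R product), DMSO–THF, 30 °C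
Reagents that add atoms: none
Why: Proposed new method: lithium propargyl alkoxide adds reversibly to 3 (O1–C2) to give the racemic, rapidly interconverting malonate anion 7, while oxidative addition of 5 to zerovalent palladium gives a chiral arylpalladium bisphosphine species of divalent palladium that binds the alkyne, so that the malonate carbon attacks C4 anti to the metal (C3–C4) and reductive elimination from the vinyl(aryl)palladium forms C7′–aryl with the aryl group cis to C5 (Z). The closest known reaction type is the racemic palladium-mediated three-component coupling of propargyl alkoxides, alkylidene malonates and aryl halides to 4-arylmethylene tetrahydrofurans, taken together with enantioselective palladium–bisphosphine Conia-ene-type additions of 1,3-dicarbonyl carbanions to alkynes. The oxolane ring closes in the 5-exo-dig mode. The only new stereocentre, C2, is controlled by the chiral bisphosphine on palladium through dynamic kinetic resolution, because retro-oxa-Michael racemisation of 7 is fast, the cyclisation is irreversible, and the catalyst should close the enantiomer whose C2 aryl group points away from the ligand in the ring-forming transition state. The step needs enantioselection at C2, anti addition across the alkyne and preference for arylative over palladium-free protonative cyclisation, and the malonate secures these because its stabilised anion is at once a good leaving group for racemisation and a soft nucleophile for outer-sphere attack, while C3 becomes quaternary on closure and thereby locks C2. The lithium counter-ion and the THF-rich medium are chosen to keep the uncatalysed cyclisation of 7 slow.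

Step 4
Reactants: 8 dimethyl (2R,4Z)-4-[4-(benzyloxy)-3-methoxybenzylidene]-2-[3,4-bis(benzyloxy)phenyl]oxolane-3,3-dicarboxylate
Product: 9 methyl (2S,3S,4Z)-4-[4-(benzyloxy)-3-methoxybenzylidene]-2-[3,4-bis(benzyloxy)phenyl]oxolane-3-carboxylate
Conditions: LiCl, H2O, DMSO, 150 °C
Reagents that add atoms: none
Why: Krapcho dealkoxycarbonylation, in which chloride demethylates one ester, the carboxylate loses CO2 and water protonates the enolate at C3, and since the remaining C3–H stays exchangeable in the hot, weakly basic medium the ester should settle trans to the C2 aryl group under thermodynamic control (3S), while non-enolisable C2 keeps its configuration and the C4=C7′ bond stays conjugated with the guaiacyl ring.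

Step 5
Reactants: 9 methyl (2S,3S,4Z)-4-[4-(benzyloxy)-3-methoxybenzylidene]-2-[3,4-bis(benzyloxy)phenyl]oxolane-3-carboxylate
Product: 10 [(2S,3R,4Z)-4-[4-(benzyloxy)-3-methoxybenzylidene]-2-[3,4-bis(benzyloxy)phenyl]oxolan-3-yl]methanol
Conditions: LiAlH4, THF, 0 °C
Reagents that add atoms: none
Why: Hydride reduction of the ester with LiAlH4 gives the primary alcohol faster than C3 can epimerise, and the benzyl ethers, the ring ether and the styrenyl alkene are inert to the reagent.

Step 6
Reactants: 10 [(2S,3R,4Z)-4-[4-(benzyloxy)-3-methoxybenzylidene]-2-[3,4-bis(benzyloxy)phenyl]oxolan-3-yl]methanol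
Product: 11 [(2S,3R,4Z)-4-[4-(benzyloxy)-3-methoxybenzylidene]-2-[3,4-bis(benzyloxy)phenyl]oxolan-3-yl]methyl acetate
Conditions: Ac2O, pyridine, DMAP (cat.), CH2Cl2, 0 to 25 °C
Reagents that add atoms: acetic anhydride, CC(=O)OC(C)=O
Why: DMAP-catalysed acylation of the only free hydroxyl group installs the acetate while all three phenols are still benzylated, so no phenol can compete.

Step 7
Reactants: 11 [(2S,3R,4Z)-4-[4-(benzyloxy)-3-methoxybenzylidene]-2-[3,4-bis(benzyloxy)phenyl]oxolan-3-yl]methyl acetate
Product: 12 [(2S,3R,4R)-2-(3,4-dihydroxyphenyl)-4-(4-hydroxy-3-methoxybenzyl)oxolan-3-yl]methyl acetate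
Conditions: H2 (1 atm), Pd/C, EtOAc, 25 °C, exclusion of air on work-up
Reagents that add atoms: none
Why: Heterogeneous catalytic hydrogenation delivers hydrogen to the C4=C7′ face opposite the adjacent C3 acetoxymethyl group, which places the new benzyl group cis to it (4R), and the same catalyst hydrogenolyses the three aryl benzyl ethers, which should cleave faster than the ring C2–O1 bond in neutral ethyl acetate.

Compound list
1 | 3,4-bis(benzyloxy)benzaldehyde | O=Cc1ccc(OCc2ccccc2)c(OCc2ccccc2)c1 | starting material
2 | dimethyl malonate | COC(=O)CC(=O)OC | starting material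
3 | dimethyl 2-[3,4-bis(benzyloxy)benzylidene]malonate | COC(=O)C(=Cc1ccc(OCc2ccccc2)c(OCc2ccccc2)c1)C(=O)OC | intermediate
4 | 4-iodo-2-methoxyphenol | COc1cc(I)ccc1O | starting material
5 | 1-(benzyloxy)-4-iodo-2-methoxybenzene | COc1cc(I)ccc1OCc1ccccc1 | intermediate
6 | propargyl alcohol (prop-2-yn-1-ol) | C#CCO | starting material
7 | lithium enolate of dimethyl 2-{[3,4-bis(benzyloxy)phenyl](prop-2-yn-1-yloxy)methyl}malonate, both enantiomers, interconverting, formed in the flask and not isolated | [Li+].COC(=O)[C-](C(=O)OC)C(OCC#C)c1ccc(OCc2ccccc2)c(OCc2ccccc2)c1 | intermediate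
8 | dimethyl (2R,4Z)-4-[4-(benzyloxy)-3-methoxybenzylidene]-2-[3,4-bis(benzyloxy)phenyl]oxolane-3,3-dicarboxylate | COc1cc(/C=C2\CO[C@H](c3ccc(OCc4ccccc4)c(OCc4ccccc4)c3)C2(C(=O)OC)C(=O)OC)ccc1OCc1ccccc1 | intermediate
9 | methyl (2S,3S,4Z)-4-[4-(benzyloxy)-3-methoxybenzylidene]-2-[3,4-bis(benzyloxy)phenyl]oxolane-3-carboxylate (ester trans to the C2 aryl group) | COc1cc(/C=C2\CO[C@H](c3ccc(OCc4ccccc4)c(OCc4ccccc4)c3)[C@H]2C(=O)OC)ccc1OCc1ccccc1 | intermediate
10 | [(2S,3R,4Z)-4-[4-(benzyloxy)-3-methoxybenzylidene]-2-[3,4-bis(benzyloxy)phenyl]oxolan-3-yl]methanol | COc1cc(/C=C2\CO[C@H](c3ccc(OCc4ccccc4)c(OCc4ccccc4)c3)[C@H]2CO)ccc1OCc1ccccc1 | intermediate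
11 | [(2S,3R,4Z)-4-[4-(benzyloxy)-3-methoxybenzylidene]-2-[3,4-bis(benzyloxy)phenyl]oxolan-3-yl]methyl acetate | COc1cc(/C=C2\CO[C@H](c3ccc(OCc4ccccc4)c(OCc4ccccc4)c3)[C@H]2COC(C)=O)ccc1OCc1ccccc1 | intermediate
12 | [(2S,3R,4R)-2-(3,4-dihydroxyphenyl)-4-(4-hydroxy-3-methoxybenzyl)oxolan-3-yl]methyl acetate (CNP0273854.1) | COc1cc(C[C@H]2CO[C@H](c3ccc(O)c(O)c3)[C@H]2COC(C)=O)ccc1O | target

Total step count: 7. Longest linear sequence: 6 (steps 1, 3, 4, 5, 6 and 7; step 2 is the side branch that supplies 5).

Steps most likely to fail

Step 3. The risk is insufficient discrimination between the two interconverting enantiomers of 7: cyclisation may outrun their racemisation, or the ligand may not discriminate between them. Palladium-free protonative cyclisation of 7, or direct arylation of the alkyne terminus, would also erode the outcome. Fallback, by known chemistry: set out from 3, 5 and 6 and run the coupling in its established racemic form (n-BuLi, PdCl2(PPh3)2, DMSO–THF, 25 °C). This should give racemic dimethyl (4Z)-4-[4-(benzyloxy)-3-methoxybenzylidene]-2-[3,4-bis(benzyloxy)phenyl]oxolane-3,3-dicarboxylate F1. F1 is then resolved by preparative chromatography on a chiral stationary phase (supercritical CO2–methanol on amylose tris(3,5-dimethylphenylcarbamate)). The 2R enantiomer is collected and its configuration confirmed; it is 8, where the route is rejoined.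

Step 4. Three processes may interfere:
- protonation of the C3 enolate on the face away from the C2 aryl group, leaving 2,3-cis ester that does not fully equilibrate;
- migration of the C4=C7′ double bond into conjugation with the ester through the extended enolate at 150 °C;
- reversible ring opening of the enolate, which would erode C2.

Fallback: set out from 8 and divide the change into three mild, separately monitored events.
- One ester, expected to be the one trans to the C2 aryl group, is saponified with KOH (1.1 equiv) in aqueous methanol at 60 °C and acidified with HCl. This gives the half-ester (2R,3R,4Z)-4-[4-(benzyloxy)-3-methoxybenzylidene]-2-[3,4-bis(benzyloxy)phenyl]-3-(methoxycarbonyl)oxolane-3-carboxylic acid F2.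
- F2 is decarboxylated by warming in toluene with a trace of Et3N (110 °C). This should give 9 together with its C3 epimer, methyl (2S,3R,4Z)-4-[4-(benzyloxy)-3-methoxybenzylidene]-2-[3,4-bis(benzyloxy)phenyl]oxolane-3-carboxylate F3.
- The mixture is equilibrated with catalytic NaOMe in methanol at 0 °C and quenched as soon as F3 is consumed, before the alkene can move, so that the route is rejoined at 9.

Step 7. The risks are hydrogenolysis of the benzylic C2–O1 or allylic C5–O1 bond competing with alkene saturation, palladium-induced migration of the C4=C7′ bond before reduction, and imperfect facial selectivity at C4. Fallback: set out from 11 and separate the two events.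
- The alkene alone is saturated with H2 (1 atm) over Rh/Al2O3 in EtOAc, a catalyst that reduces alkenes but is poor at C–O hydrogenolysis. This gives [(2S,3R,4R)-4-[4-(benzyloxy)-3-methoxybenzyl]-2-[3,4-bis(benzyloxy)phenyl]oxolan-3-yl]methyl acetate F4, from which any C4 epimer can be removed by chromatography or crystallisation at this lipophilic stage.
- F4 is then debenzylated by transfer hydrogenolysis (Pd/C, 1,4-cyclohexadiene, EtOAc–EtOH, 25 °C). No allylic ether remains at that point and the limited hydrogen supply should spare C2–O1, so the route is rejoined at 12.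

Further compounds
F1 | step 3 | racemic dimethyl (4Z)-4-[4-(benzyloxy)-3-methoxybenzylidene]-2-[3,4-bis(benzyloxy)phenyl]oxolane-3,3-dicarboxylate | COc1cc(/C=C2\COC(c3ccc(OCc4ccccc4)c(OCc4ccccc4)c3)C2(C(=O)OC)C(=O)OC)ccc1OCc1ccccc1
F2 | step 4 | (2R,3R,4Z)-4-[4-(benzyloxy)-3-methoxybenzylidene]-2-[3,4-bis(benzyloxy)phenyl]-3-(methoxycarbonyl)oxolane-3-carboxylic acid (acid group trans to the C2 aryl group) | COc1cc(/C=C2\CO[C@H](c3ccc(OCc4ccccc4)c(OCc4ccccc4)c3)[C@@]2(C(=O)OC)C(O)=O)ccc1OCc1ccccc1
F3 | step 4 | methyl (2S,3R,4Z)-4-[4-(benzyloxy)-3-methoxybenzylidene]-2-[3,4-bis(benzyloxy)phenyl]oxolane-3-carboxylate (ester cis to the C2 aryl group) | COc1cc(/C=C2\CO[C@H](c3ccc(OCc4ccccc4)c(OCc4ccccc4)c3)[C@@H]2C(=O)OC)ccc1OCc1ccccc1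
F4 | step 7 | [(2S,3R,4R)-4-[4-(benzyloxy)-3-methoxybenzyl]-2-[3,4-bis(benzyloxy)phenyl]oxolan-3-yl]methyl acetate | COc1cc(C[C@H]2CO[C@H](c3ccc(OCc4ccccc4)c(OCc4ccccc4)c3)[C@H]2COC(C)=O)ccc1OCc1ccccc1
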